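The constants are invented.

Time comes first: does a flask stirred for 3.0 min reach its balance, or is it caught on the way?

substrate 10 mM (fed, over 4.0 s); reagent 0.700 equiv; free catalyst 10 mol%; added ligand 4.5 mM; time 3.0 min

    substrate + reagent ⇌ target (K1 = 390 M⁻¹, k1 = 2340 M⁻¹ s⁻¹)
    substrate + reagent ⇌ isomer of the product (K2 = 1950 M⁻¹, k2 = 755 M⁻¹ s⁻¹)
    target + free catalyst ⇌ isomer of the product + free catalyst, rate k3*[free catalyst]*[target] forward; the back reaction follows from the equilibrium constant (k3 = 12.0 M⁻¹ s⁻¹)
    free catalyst + added ligand ⇌ idle complex (K4 = 2400 M⁻¹, k4 = 172 M⁻¹ s⁻¹)
    free catalyst → spent catalyst (k5 = 0.0918 s⁻¹)

- at 3.0 min, what has stopped the reaction, if anything has (it is still moving / forward and back rates have come level / the reagent has run out first / all of the substrate has reacted / no working catalyst is left)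
- how much of the substrate has reacted by 3.0 min
- how much target there is at 3.0 min, in percent of the substrate charged
- amount of target if the flask were left three thousand times as long, in percent of the substrate charged

- the reaction counts as stopped when no species that holds the substrate changes by six tenths of a point or more over the second half of the time
- run time (flask): 3.0 min

I hold two times against each other. One is what remains after the feed, 176 s. The other is the half-life of the slower back step of the two additions, the one from the isomer of the product, 1.79 s, which is longer than that of the back step from the target. The first is 98.3 times the second, so I stop reckoning rates and reckon the balance.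

The catalysed step joins target and isomer of the product with the constant 5.00, which is the quotient of the two addition constants, so I leave it out of the balance. What I carry is the joint binding constant, the sum of the two addition constants, 2340 M⁻¹: c(target) + c(isomer of the product) equals it times c(substrate) times c(reagent).

With 10 mM of substrate and 7.00 mM of reagent, the quadratic gives 6.28 mM added. Even the limiting reagent, here the reagent itself, keeps 0.721 mM free, so I expect forward and back rates to be level. The target's share of the added material is 16.7%, which gives 10.5%, and I expect the same after a very long time.

The forecast says forward and back rates have come level, with 62.8% reacted, 10.5% target at the asked time and 10.5% in the long run, holding that “the mixture reaches full equilibrium within seconds to tens of seconds”.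

The simulation says the same of the flask: forward and back rates have come level.

| | my reckoning | forecast | flask |
|---|---|---|---|
| reacted | 62.8% | 62.8% | 62.8% |
| target, asked time | 10.5% | 10.5% | 10.5% |
| target, left very long | 10.5% | 10.5% | 10.5% |

I take the neighbouring flask with 2.80 equiv of reagent, everything else as in the recipe. The same joint binding constant, now with 28.0 mM of reagent, gives 9.77 mM added, which is 97.7% reacted and 16.3% target. The simulated neighbouring flask shows 97.7% reacted, 16.3% target and 81.4% isomer of the product, with 2.3% of the substrate still unbound.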